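The readings were generated by integration with constants of no real substance.

One number, the pairing number, carries this reckoning: rate constant times starting concentration of J times time, which the field calls a Damköhler number. For two partners charged together in equal amounts and reacting by one second-order step with no other path, the part of J left is one over one plus that number; we apply this to Z added in portions as an approximation.

| setting | dusk | dawn | flask |
|---|---|---|---|
| J | 0.28 M | 0.44 M | 0.20 M |
| Z | 0.98 equiv (in portions, 4) | 0.98 equiv (in portions, 4) | 0.980 equiv (in portions, 4) |
| remark | run made earlier; portions every 3.0 min | run made earlier; portions every 3.0 min | the portions of Z follow each other after 3.0 min, the first at the start |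
| time |  |  | 80 min |

| run | time / min | J / % | D / % |
|---|---|---|---|
| dusk | 5.00 | 64.6 | 15.1 |
| dusk | 15.0 | 21.5 | 32.3 |
| dusk | 30.0 | 8.4 | 36.0 |
| dusk | 40.0 | 7.0 | 37.1 |
| dusk | 60.0 | 7.0 | 40.4 |
| dusk | 80.0 | 5.4 | 41.4 |
| dawn | 5.00 | 59.9 | 19.7 |
| dawn | 15.0 | 14.6 | 38.4 |
| dawn | 30.0 | 6.0 | 38.7 |
| dawn | 40.0 | 5.4 | 40.9 |
| dawn | 60.0 | 4.8 | 43.5 |
| dawn | 80.0 | 3.8 | 44.6 |

(scatter of a reading: 0.5 percentage points)

- the analysis behind the earlier runs scatters by 0.5 percentage points, standard deviation
- the reaction counts as stopped when no species that holds the J changes by six tenths of a point or more over the second half of the time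
- what has gone from J into another species counts as reacted, even if it can come back

- the state of affairs at 80 min: stopped, and by what, or still going (Z has run out first / it is still moving / all of J has reacted / forward and back rates have come level)
- part of the J gone at 80 min
- the D standing at 80 min, as a percentage of the J charged

The last J readings give an apparent rate constant for each run, 0.782 /M/min from dusk and 0.719 /M/min from dawn, so concentration enters roughly as the number says. Their mean, 0.751 /M/min, times 0.20 M and 80 min, makes the pairing number of the flask 12.0. We therefore expect 7.69% of J left. At 40.0 min the number is 6.00 and J stands at 14.3%, so by this estimate J still falls 6.6 percentage points over the rest of the time, against a scatter of 0.5 points: still moving.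

One number is not enough. For dusk at 30.0 min it gives 13.7% of J against a reading of 8.4%, and it does not say where J goes. D needs a second reading: dusk ended with D at 43.8% of the J gone, which gives us 40.4% of D.

The forecast says it is still moving, with 92.8% gone and 39% of D: “The flask is more dilute and slower, so it should still be moving.”

In the flask, it is still moving, with 92.9% gone and 39.8% of D. Its 7.07% of J puts the pairing number at 13.1, against our 12.0.

    J + Z → D + L (k = 0.640 /M/min)
    D ⇌ Q (K = 0.930, k = 0.0980 /min)
    J ⇌ X (K = 1.60, k = 0.0440 /min)

Read at 20 min, the same flask should by the number hold 25.0% of J; it held 18.4%, with 30.2% as X. While Z was still being added to the flask, J fed both D and X, and X stood at 24.9% at 9.00 min. Later X gave J back, falling from 25.8% at 40.0 min to 17.1% at 80.0 min, while part of D passed on into Q, which stood at 36.0% at 80.0 min.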